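## The problem

The target 15 is a single oxolane (O1, C2 to C5) with three contiguous stereocentres. C2 (S) carries a 3,4,5-trimethoxyphenyl group, C3 (R) a hydroxymethyl group and C4 (R) a 3,4,5-trimethoxybenzyl group whose benzylic carbon is called C7' below; C5 is a methylene. The aryl and hydroxymethyl groups are trans, which a five-membered ring adopts readily. The hydroxymethyl and benzyl groups are cis, which it does not, so C4 has to be made under kinetic control. C2 is the natural place for a catalyst to set absolute configuration; C3 can follow C2 thermodynamically while it is α to a carbonyl group, and C4 can follow C3 if it is made last by addition to a trigonal carbon from the face away from the C3 substituent. The weak point is the C2–O1 bond, a benzylic ether to an electron-rich arene: strong acid ionises it (epimerisation, ring opening, Friedel–Crafts closure onto the second arene) and forcing hydrogenation cleaves it. The six methyl ethers are robust but make both arenes nucleophilic toward cations and carbenes. The enabling feature is that C2–H is both benzylic and α to O1, hence hydridic, and that C2 is linked to C3 through O1–C5–C4 in a 1,5 relationship. If C3 is a carbene carbon and C4 is the internal carbon of a styrene, a 1,5 C–H insertion closes the ring at C2–C3, the alkene tames the carbene, and the C4 benzylidene that results is the handle for the last stereocentre.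

## Retrosynthesis

**15 to 14 (C4–H and C7'–H).** The C4 stereocentre is removed first by drawing a C4=C7' double bond, giving benzylidene alcohol 14. The cis C3/C4 relationship is then the kinetic result of hydrogen adding anti to the C3 hydroxymethyl group. The forward step must reduce a trisubstituted styrene without cleaving the benzylic C2–O1 bond.

**14 to 13 (CH2OH from CO2Me).** The hydroxymethyl group is traced to the methyl ester of 13. The ester is reduced before the alkene because C3–H in 13 is both α to the ester and allylic; once the ester is gone, C3 can no longer epimerise and the alkene can no longer slide into conjugation. The forward step needs a non-basic hydride at low temperature.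

**13 to 11 through 12 (C2–C3).** The ring is opened between its two adjacent stereocentres, giving the achiral, acyclic vinyldiazoacetate 11, in which C3 is the diazo carbon and C2 a benzylic ether methylene.
- Cutting O1–C2 instead would call for a benzylic etherification that invites ionisation and loss of configuration.
- Cutting C3–C4 would leave C2 to be set beforehand in an acyclic ether.
- The C2–C3 cut lets one chiral catalyst set C2 in the ring-forming step and leaves C3 to settle trans by equilibration of the kinetic ester 12 to 13.
- The forward reaction must insert at the carbene carbon, not at the styryl terminus, and must distinguish two enantiotopic hydrogens.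

**11 to 10 (C=N2).** The diazo group is removed to give the β,γ-unsaturated ester 10, whose methylene is activated by both the ester and the alkene. Diazo transfer must not disturb the alkene geometry.

**10 to 9, 8 and 7 (C3–carbonyl bond).** The ester carbon of 10 is cut off as carbon monoxide, leading to allylic carbonate 9, allylic alcohol 8 and the conjugated ester 7. The carbonyl carbon of 7 thus becomes C3 and the inserted CO becomes the hydroxymethyl carbon. A Stobbe-type condensation would reach a related skeleton in one step, but with the aryl group cis to the carbon that must become the carbene; the longer sequence from 7 keeps the aryl group trans to it. The carbonylation must capture the allyl unit at its unsubstituted end before the geometry is lost.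

**7 to 5 (and mesylate 6), then 3 and 4 (C4=C7').** The trisubstituted alkene is cut by an aldol condensation between the enolate of β-alkoxy ester 3 and aldehyde 4. Elimination through the enolate gives the more stable geometry, aryl trans to the ester, which is the one needed. The aldol stereocentres of 5 are irrelevant.

**3 to 1 and 2 (O1–C5).** The ether is cut by an oxa-Michael addition of benzylic alcohol 1 to methyl acrylate 2. The route thus starts from three commodity compounds, with the C2 aryl group from 1, C4 and C5 from 2 and the benzyl arene from 4.

## Roads not taken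

**Alternative 1:** The cut is O1–C2, with C2, C3 and C4 drawn together into a cyclopropane that carries the future C5 as a formyl group on C4 (cyclopropanecarbaldehyde A2). In the forward direction Sc(OTf)3 binds the formyl oxygen, the C2–C4 bond heterolyses toward the benzylic cation, and the formyl oxygen closes on C2 to give 2,3-dihydrofuran A1. Hydrogenation of the C4=C5 enol ether and desilylation would finish.
- Merits: ring expansion of donor–acceptor cyclopropanes is a reliable reaction class, better established than the insertion chosen here. The C3 stereocentre is carried through untouched, C2 can correct itself to trans through the reversible ionisation, and the benzyl carbon is already at its final oxidation level.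
- Weak points: A2 is a fully substituted cyclopropane with a quaternary formyl-bearing carbon and must be made as a single enantiomer, which is where most of the steps would go. One aldehyde is a weaker acceptor than the usual diester. The 3,4,5-trimethoxyphenyl donor is weaker than a 4-methoxyphenyl group because its para methoxy is twisted. The final hydrogenation faces the same facial question at C4 as the chosen plan, on an acid-labile enol ether.
- Comparison: the alternative is ahead in the precedent for its key step. The chosen plan sets against this an achiral precursor made from three commodity chemicals and absolute configuration created by a catalyst in the ring-forming step.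

**Alternative 2:** The cuts are C2–C3 and C4–C5 together: the oxolane is seen as a carbonyl ylide (C2–O1–C5) added across the alkene of the γ-aryl butenolide A4, whose γ-carbon is the future C7'. In the forward direction CsF removes the silyl group of chloro ether A5, chloride leaves, and the ylide adds to A4 anti to its aryl group to give the cis-fused bicyclic lactone A3. Hydrogenolysis of the benzylic lactone C–O bond and reduction of the freed carboxyl group would give 15.
- Merits: two C–C bonds, the ring and three stereocentres form in one step. The 3,4-cis relationship is guaranteed by the ring fusion instead of resting on a face-selective hydrogenation, a real advantage over the chosen plan. The sequence is also shorter on paper.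
- Weak points: the orientation of an unsymmetrical, non-stabilised ylide toward the butenolide is not secured by any tether and could place the aryl-bearing carbon on the wrong alkene carbon. The exo/endo preference sets C2 and is uncertain. The γ-hydrogen of A4 is acidic, so fluoride can racemise it. The hydrogenolysis must distinguish two benzylic C–O bonds to identical arenes.
- Comparison: the chosen plan is longer but has unambiguous regiochemistry through the tether and carries no stereocentre before the key step that could be lost.

**Alternative 3:** The cuts are O1–C2, C3–C4 and C7'–aryl. In the forward direction the alkoxide of propargyl alcohol A9 adds to arylidene malonate A7, and the malonate anion attacks the alkyne held by the arylpalladium iodide (divalent palladium) formed from aryl iodide A8 and Pd(PPh3)4. Reductive elimination gives diester A6. Krapcho loss of one ester, reduction and hydrogenation would follow along the same lines as steps 9 and 10.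
- Merits: this is the shortest road by a wide margin. One flask assembles the whole skeleton from three simple components, the reaction type is established for exactly this benzylidene oxolane pattern, and it arrives in the same series as 13.
- Weak points: C2 is formed racemic, because the oxa-Michael addition is reversible and no chiral species controls it. A single enantiomer then needs a resolution that discards half the material. The hot dealkoxycarbonylation may move the alkene.
- Comparison: in step count and precedent this alternative is clearly better, and for the racemate it would be the route of choice. The chosen plan has only catalytic control of absolute configuration to set against it, which is what the single-enantiomer target demands.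

Key step: step 8

## Assumptions

- The enantiomer of Rh2(PTTL)4, dirhodium tetrakis[N-phthaloyl-tert-leucinate], that leads to the 2S configuration is assigned by the first experiment.
- The kinetic C3 configuration is taken to be mainly cis to the aryl group, as in the dihydrobenzofuran series. The equilibration in step 8 makes the outcome independent of this.

## Route

Step 1
Reactants: 1 3,4,5-trimethoxybenzyl alcohol; 2 methyl acrylate
Product: 3 methyl 3-[(3,4,5-trimethoxyphenyl)methoxy]propanoate
Conditions: KOt-Bu (5 mol %), THF, 0 °C to rt, 2 (2 equiv)
Reagents that add atoms: none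
Why: Base-catalysed oxa-Michael addition of the benzylic alkoxide to the acrylate; catalytic alkoxide and excess acrylate should keep transesterification minor.

Step 2
Reactants: 3 methyl 3-[(3,4,5-trimethoxyphenyl)methoxy]propanoate; 4 3,4,5-trimethoxybenzaldehyde
Product: 5 methyl 3-hydroxy-3-(3,4,5-trimethoxyphenyl)-2-{[(3,4,5-trimethoxyphenyl)methoxy]methyl}propanoate (mixture of diastereomers, racemic)
Conditions: LiN(i-Pr)2 (1.1 equiv), THF, −78 °C; then 4, −78 °C; aq. NH4Cl at −78 °C
Reagents that add atoms: none
Why: Lithium enolate aldol addition; at −78 °C the β-alkoxy ester enolate should live long enough to be trapped by the aldehyde. Both new stereocentres disappear in step 3, so the diastereomer ratio does not matter.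

Step 3
Reactants: 5 methyl 3-hydroxy-3-(3,4,5-trimethoxyphenyl)-2-{[(3,4,5-trimethoxyphenyl)methoxy]methyl}propanoate
Product: 7 methyl (2E)-3-(3,4,5-trimethoxyphenyl)-2-{[(3,4,5-trimethoxyphenyl)methoxy]methyl}prop-2-enoate (aryl trans to the ester, cis to the CH2O arm), via benzylic mesylate 6 (not isolated)
Conditions: MsCl, Et3N, CH2Cl2, 0 °C; then DBU (2 equiv), 0 °C to rt
Reagents that add atoms: methanesulfonyl chloride, CS(=O)(=O)Cl (supplies the mesyl group of 6; none of its atoms remain in 7)
Why: Mesylation followed by E1cB elimination through the ester enolate; the conjugated isomer with aryl trans to the ester is the more stable one and should predominate, as in the trisubstituted cinnamates derived from Morita–Baylis–Hillman adducts.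

Step 4
Reactants: 7 methyl (2E)-3-(3,4,5-trimethoxyphenyl)-2-{[(3,4,5-trimethoxyphenyl)methoxy]methyl}prop-2-enoate
Product: 8 (2Z)-3-(3,4,5-trimethoxyphenyl)-2-{[(3,4,5-trimethoxyphenyl)methoxy]methyl}prop-2-en-1-ol (aryl cis to the benzyloxymethyl arm)
Conditions: i-Bu2AlH (2.5 equiv), CH2Cl2, −78 to −20 °C; aq. potassium sodium tartrate
Reagents that add atoms: none
Why: 1,2-Reduction of a conjugated ester to the allylic alcohol by the aluminium hydride; the alkene and its geometry are not touched.

Step 5
Reactants: 8 (2Z)-3-(3,4,5-trimethoxyphenyl)-2-{[(3,4,5-trimethoxyphenyl)methoxy]methyl}prop-2-en-1-ol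
Product: 9 methyl (2E)-3-(3,4,5-trimethoxyphenyl)-2-{[(3,4,5-trimethoxyphenyl)methoxy]methyl}prop-2-en-1-yl carbonate (same geometry as 8)
Conditions: ClCO2Me, pyridine, DMAP (cat.), CH2Cl2, 0 °C to rt
Reagents that add atoms: methyl chloroformate, COC(=O)Cl
Why: Acylation of a primary allylic alcohol; the carbonate is the leaving group and the internal methoxide source for the next step.

Step 6
Reactants: 9 methyl (2E)-3-(3,4,5-trimethoxyphenyl)-2-{[(3,4,5-trimethoxyphenyl)methoxy]methyl}prop-2-en-1-yl carbonate
Product: 10 methyl (3Z)-4-(3,4,5-trimethoxyphenyl)-3-{[(3,4,5-trimethoxyphenyl)methoxy]methyl}but-3-enoate (aryl cis to the benzyloxymethyl arm)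
Conditions: Pd(OAc)2 (2 mol %), PPh3 (8 mol %), CO (10 atm), toluene, 50 °C
Reagents that add atoms: carbon monoxide, [C-]#[O+]
Why: Palladium-catalysed decarboxylative carbonylation of an allylic carbonate: zerovalent palladium ionises 9 to the π-allyl complex with the aryl group syn, CO2 is lost, CO inserts at the unsubstituted terminus and the methoxide closes the β,γ-unsaturated ester. Fast capture under CO pressure should keep the alkene geometry.

Step 7
Reactants: 10 methyl (3Z)-4-(3,4,5-trimethoxyphenyl)-3-{[(3,4,5-trimethoxyphenyl)methoxy]methyl}but-3-enoate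
Product: 11 methyl (3Z)-2-diazo-4-(3,4,5-trimethoxyphenyl)-3-{[(3,4,5-trimethoxyphenyl)methoxy]methyl}but-3-enoate (aryl cis to the benzyloxymethyl arm, trans to the diazo carbon)
Conditions: p-ABSA (1.3 equiv), DBU (1.5 equiv), MeCN, 0 °C; used without storage
Reagents that add atoms: 4-acetamidobenzenesulfonyl azide (p-ABSA), CC(=O)Nc1ccc(cc1)S(=O)(=O)N=[N+]=[N-]
Why: Regitz diazo transfer to a methylene activated by both the ester and the alkene, the standard entry to vinyldiazoacetates. Low temperature and prompt use limit electrocyclisation of the vinyl diazo unit to a pyrazole.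

Step 8
Reactants: 11 methyl (3Z)-2-diazo-4-(3,4,5-trimethoxyphenyl)-3-{[(3,4,5-trimethoxyphenyl)methoxy]methyl}but-3-enoate
Product: 13 methyl (2S,3S,4Z)-2-(3,4,5-trimethoxyphenyl)-4-[(3,4,5-trimethoxyphenyl)methylidene]oxolane-3-carboxylate (aryl and ester trans; benzylidene aryl cis to C5), via 2,3-cis ester 12 (not isolated)
Conditions: Rh2(PTTL)4 (1 mol %, the enantiomer that delivers 2S), toluene, −40 to 0 °C, slow addition of 11; then DBU (0.2 equiv), 0 °C
Reagents that add atoms: none
Why: Proposed new method: Rh2(PTTL)4 expels N2 from 11 to give a dirhodium carbene at C3 flanked by the ester (acceptor) and the styryl group (donor), and the hydridic C2–H bond, benzylic and α to O1, passes its hydrogen to C3 while the C2–C3 bond forms in one three-centre transition state. The closest known reaction type is the enantioselective dirhodium-carboxylate-catalysed 1,5 C–H insertion of aryldiazoacetates into benzylic ether C–H bonds, which gives 2-aryl-2,3-dihydrobenzofuran-3-carboxylates; here an alkene carbon takes the place of the arene carbon that carries the tether, and this has not been shown. The oxolane closes by 1,5-insertion through a five-membered transition state made of C3, C4, C5, O1 and C2, whereas attack of O1 on the carbene would need a four-membered oxonium ylide and is not expected to compete. C2 is set by the chiral carboxylate ligands, which choose between the two enantiotopic benzylic hydrogens. C3 is formed under kinetic control, by analogy mainly cis to the aryl group (12), and catalytic DBU then equilibrates it through the ester dienolate to the more stable 2,3-trans ester 13, α-protonation being the kinetically preferred return path. The step needs site selectivity for the carbene carbon over the vinylogous styryl carbon, which is also 1,5 to C2–H; the aryl group on that carbon, the non-polar solvent and the carboxylate ligands all disfavour vinylogous attack. The aryl group lies trans to the carbene carbon, so it neither twists the alkene out of conjugation nor cyclises onto the carbene, and the alkene geometry is carried unchanged into the (Z)-benzylidene of 13.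

Step 9
Reactants: 13 methyl (2S,3S,4Z)-2-(3,4,5-trimethoxyphenyl)-4-[(3,4,5-trimethoxyphenyl)methylidene]oxolane-3-carboxylate
Product: 14 [(2S,3R,4Z)-2-(3,4,5-trimethoxyphenyl)-4-[(3,4,5-trimethoxyphenyl)methylidene]oxolan-3-yl]methanol (aryl and CH2OH trans)
Conditions: i-Bu2AlH (3 equiv), CH2Cl2, −78 °C; aq. potassium sodium tartrate
Reagents that add atoms: none
Why: Reduction of the ester to the primary alcohol with a non-basic hydride at low temperature, so the acidic allylic C3–H is not disturbed. The change of descriptor at C3 is only a change in priority; the geometry is that of 13.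

Step 10
Reactants: 14 [(2S,3R,4Z)-2-(3,4,5-trimethoxyphenyl)-4-[(3,4,5-trimethoxyphenyl)methylidene]oxolan-3-yl]methanol
Product: 15 [(2S,3R,4R)-2-(3,4,5-trimethoxyphenyl)-4-[(3,4,5-trimethoxyphenyl)methyl]oxolan-3-yl]methanol (2,3-trans, 3,4-cis)
Conditions: H2 (1 atm), 10% Pd on carbon, EtOAc, rt, stopped at one equivalent of H2
Reagents that add atoms: none
Why: Heterogeneous hydrogenation of the exocyclic styrene, with hydrogen delivered to the face of C4 anti to the adjacent C3 hydroxymethyl group; the C2 aryl group on the other face is one atom further away, and this sense is the one established for 2-aryl-4-benzylidene-3-(hydroxymethyl)oxolanes of the lignan series. Neutral solvent, low pressure and a short reaction time should spare the benzylic C2–O1 bond.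

## Compound list

1 | 3,4,5-trimethoxybenzyl alcohol | COc1cc(CO)cc(OC)c1OC | starting material
2 | methyl acrylate | C=CC(=O)OC | starting material
3 | methyl 3-[(3,4,5-trimethoxyphenyl)methoxy]propanoate | COC(=O)CCOCc1cc(OC)c(OC)c(OC)c1 | intermediate
4 | 3,4,5-trimethoxybenzaldehyde | COc1cc(C=O)cc(OC)c1OC | starting material
5 | methyl 3-hydroxy-3-(3,4,5-trimethoxyphenyl)-2-{[(3,4,5-trimethoxyphenyl)methoxy]methyl}propanoate (diastereomer mixture, racemic) | COC(=O)C(COCc1cc(OC)c(OC)c(OC)c1)C(O)c1cc(OC)c(OC)c(OC)c1 | intermediate
6 | methyl 3-(methanesulfonyloxy)-3-(3,4,5-trimethoxyphenyl)-2-{[(3,4,5-trimethoxyphenyl)methoxy]methyl}propanoate (diastereomer mixture) | COC(=O)C(COCc1cc(OC)c(OC)c(OC)c1)C(OS(C)(=O)=O)c1cc(OC)c(OC)c(OC)c1 | intermediate (not isolated)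
7 | methyl (2E)-3-(3,4,5-trimethoxyphenyl)-2-{[(3,4,5-trimethoxyphenyl)methoxy]methyl}prop-2-enoate | COc1cc(/C=C(\COCc2cc(OC)c(OC)c(OC)c2)C(=O)OC)cc(OC)c1OC | intermediate
8 | (2Z)-3-(3,4,5-trimethoxyphenyl)-2-{[(3,4,5-trimethoxyphenyl)methoxy]methyl}prop-2-en-1-ol | COc1cc(/C=C(\COCc2cc(OC)c(OC)c(OC)c2)CO)cc(OC)c1OC | intermediate
9 | methyl (2E)-3-(3,4,5-trimethoxyphenyl)-2-{[(3,4,5-trimethoxyphenyl)methoxy]methyl}prop-2-en-1-yl carbonate | COc1cc(/C=C(\COCc2cc(OC)c(OC)c(OC)c2)COC(=O)OC)cc(OC)c1OC | intermediate
10 | methyl (3Z)-4-(3,4,5-trimethoxyphenyl)-3-{[(3,4,5-trimethoxyphenyl)methoxy]methyl}but-3-enoate | COc1cc(/C=C(\COCc2cc(OC)c(OC)c(OC)c2)CC(=O)OC)cc(OC)c1OC | intermediate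
11 | methyl (3Z)-2-diazo-4-(3,4,5-trimethoxyphenyl)-3-{[(3,4,5-trimethoxyphenyl)methoxy]methyl}but-3-enoate | COc1cc(/C=C(\COCc2cc(OC)c(OC)c(OC)c2)C(=[N+]=[N-])C(=O)OC)cc(OC)c1OC | intermediate
12 | methyl (2S,3R,4Z)-2-(3,4,5-trimethoxyphenyl)-4-[(3,4,5-trimethoxyphenyl)methylidene]oxolane-3-carboxylate (2,3-cis) | COc1cc(/C=C2\CO[C@H](c3cc(OC)c(OC)c(OC)c3)[C@@H]2C(=O)OC)cc(OC)c1OC | intermediate (not isolated)
13 | methyl (2S,3S,4Z)-2-(3,4,5-trimethoxyphenyl)-4-[(3,4,5-trimethoxyphenyl)methylidene]oxolane-3-carboxylate (2,3-trans) | COc1cc(/C=C2\CO[C@H](c3cc(OC)c(OC)c(OC)c3)[C@H]2C(=O)OC)cc(OC)c1OC | intermediate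
14 | [(2S,3R,4Z)-2-(3,4,5-trimethoxyphenyl)-4-[(3,4,5-trimethoxyphenyl)methylidene]oxolan-3-yl]methanol | COc1cc(/C=C2\CO[C@H](c3cc(OC)c(OC)c(OC)c3)[C@H]2CO)cc(OC)c1OC | intermediate
15 | [(2S,3R,4R)-2-(3,4,5-trimethoxyphenyl)-4-[(3,4,5-trimethoxyphenyl)methyl]oxolan-3-yl]methanol | COc1cc(C[C@H]2CO[C@H](c3cc(OC)c(OC)c(OC)c3)[C@H]2CO)cc(OC)c1OC | target

## Step count and least certain steps

Total steps: 10. Longest linear sequence: 10 (from 1 and 2; aldehyde 4 enters in step 2).

**Step 8 (key step, proposed new method).**
- What may go wrong: thermal electrocyclisation of the vinyl diazo unit before the catalyst engages; reaction at the vinylogous styryl carbon, or hydride abstraction followed by collapse there; weak discrimination between the enantiotopic C2 hydrogens; during the C3 equilibration, migration of the alkene into conjugation with the ester, or reversible β-elimination of O1 that would erode C2.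
- Fallback, known chemistry throughout, setting out from 4 and coming back at 15:
  - Stobbe condensation of 4 with dimethyl succinate (NaOMe, MeOH) would give the half-ester (3E)-3-(methoxycarbonyl)-4-(3,4,5-trimethoxyphenyl)but-3-enoic acid F1.
  - Asymmetric hydrogenation with a cationic rhodium bisphosphine catalyst such as [Rh(cod)(Me-DuPhos)]BF4 (ligand antipode chosen for the R product) would give (3R)-3-(methoxycarbonyl)-4-(3,4,5-trimethoxyphenyl)butanoic acid F2.
  - Reduction of the ester beside the carboxylate (Ca(BH4)2, then acid) would give the lactone (4R)-4-[(3,4,5-trimethoxyphenyl)methyl]oxolan-2-one F3.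
  - Aldol addition of its lithium enolate (LiN(SiMe3)2, THF, −78 °C) to a second portion of 4, anti to the benzyl group, would give the trans-lactone (3S,4R)-3-[hydroxy(3,4,5-trimethoxyphenyl)methyl]-4-[(3,4,5-trimethoxyphenyl)methyl]oxolan-2-one F4 as carbinol epimers.
  - LiAlH4 would give the triol (2R,3R)-2-[hydroxy(3,4,5-trimethoxyphenyl)methyl]-3-[(3,4,5-trimethoxyphenyl)methyl]butane-1,4-diol F5.
  - Mild acid (camphorsulfonic acid, CH2Cl2, 0 °C) would close the oxolane by attack of the C5 hydroxyl on the benzylic cation, trans to the C3 substituent, to give 15.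
  - The trans-lactone maps onto the 3,4-cis oxolane, so C4 comes from the hydrogenation catalyst, C3 from the lactone and C2 from the ring closure.

**Step 6.**
- What may go wrong: syn–anti interconversion of the π-allyl complex, which would scramble the alkene geometry, and capture of the allyl unit by methoxide instead of CO.
- Fallback, setting out from 7 and coming back at 10, with no allyl–metal intermediate (Arndt–Eistert homologation):
  - Saponification (LiOH, THF/H2O) to (2E)-3-(3,4,5-trimethoxyphenyl)-2-{[(3,4,5-trimethoxyphenyl)methoxy]methyl}prop-2-enoic acid F6.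
  - Oxalyl chloride to (2E)-3-(3,4,5-trimethoxyphenyl)-2-{[(3,4,5-trimethoxyphenyl)methoxy]methyl}prop-2-enoyl chloride F7.
  - Excess diazomethane to (3E)-1-diazo-4-(3,4,5-trimethoxyphenyl)-3-{[(3,4,5-trimethoxyphenyl)methoxy]methyl}but-3-en-2-one F8.
  - Wolff rearrangement (PhCO2Ag, Et3N, MeOH), in which the alkenyl group migrates with its geometry and methanol traps the ketene, to give 10.

**Step 10.**
- What may go wrong: poor facial selectivity if the hydroxyl group anchors the substrate to the metal surface on its own face; hydrogenolysis of the benzylic C2–O1 bond; migration of the alkene into the ring.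
- Fallback, setting out from 13 and coming back at 15: the order of the last two steps is reversed, so that the bulkier, non-anchoring ester steers the hydrogenation. Hydrogenation of 13 (H2, 10% Pd on carbon, EtOAc) would give methyl (2S,3S,4R)-2-(3,4,5-trimethoxyphenyl)-4-[(3,4,5-trimethoxyphenyl)methyl]oxolane-3-carboxylate F9, and LiAlH4 would then give 15.

**Step 2.**
- What may go wrong: loss of the benzylic alkoxide from the enolate of 3 (retro-oxa-Michael) before the aldol addition, and retro-aldol cleavage on work-up.
- Fallback, setting out from 4 and 2 and coming back at 7, with no β-alkoxy enolate: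
  - Morita–Baylis–Hillman reaction (DABCO, neat) to methyl 2-[hydroxy(3,4,5-trimethoxyphenyl)methyl]prop-2-enoate F10.
  - HBr/H2SO4 with allylic transposition to methyl (2Z)-2-(bromomethyl)-3-(3,4,5-trimethoxyphenyl)prop-2-enoate F11.
  - Williamson etherification with the sodium alkoxide of 1 (NaH, THF, 0 °C) at the primary allylic carbon to give 7.

## Further compounds

F1 | step 8 | (3E)-3-(methoxycarbonyl)-4-(3,4,5-trimethoxyphenyl)but-3-enoic acid | COC(=O)/C(CC(=O)O)=C/c1cc(OC)c(OC)c(OC)c1
F2 | step 8 | (3R)-3-(methoxycarbonyl)-4-(3,4,5-trimethoxyphenyl)butanoic acid | COC(=O)[C@@H](CC(=O)O)Cc1cc(OC)c(OC)c(OC)c1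
F3 | step 8 | (4R)-4-[(3,4,5-trimethoxyphenyl)methyl]oxolan-2-one | COc1cc(C[C@H]2COC(=O)C2)cc(OC)c1OC
F4 | step 8 | (3S,4R)-3-[hydroxy(3,4,5-trimethoxyphenyl)methyl]-4-[(3,4,5-trimethoxyphenyl)methyl]oxolan-2-one (carbinol epimers) | COc1cc(C[C@H]2COC(=O)[C@@H]2C(O)c2cc(OC)c(OC)c(OC)c2)cc(OC)c1OC
F5 | step 8 | (2R,3R)-2-[hydroxy(3,4,5-trimethoxyphenyl)methyl]-3-[(3,4,5-trimethoxyphenyl)methyl]butane-1,4-diol (carbinol epimers) | COc1cc(C[C@@H](CO)[C@H](CO)C(O)c2cc(OC)c(OC)c(OC)c2)cc(OC)c1OC
F6 | step 6 | (2E)-3-(3,4,5-trimethoxyphenyl)-2-{[(3,4,5-trimethoxyphenyl)methoxy]methyl}prop-2-enoic acid | COc1cc(/C=C(\COCc2cc(OC)c(OC)c(OC)c2)C(=O)O)cc(OC)c1OC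
F7 | step 6 | (2E)-3-(3,4,5-trimethoxyphenyl)-2-{[(3,4,5-trimethoxyphenyl)methoxy]methyl}prop-2-enoyl chloride | COc1cc(/C=C(\COCc2cc(OC)c(OC)c(OC)c2)C(Cl)=O)cc(OC)c1OC
F8 | step 6 | (3E)-1-diazo-4-(3,4,5-trimethoxyphenyl)-3-{[(3,4,5-trimethoxyphenyl)methoxy]methyl}but-3-en-2-one | COc1cc(/C=C(\COCc2cc(OC)c(OC)c(OC)c2)C(=O)C=[N+]=[N-])cc(OC)c1OC
F9 | step 10 | methyl (2S,3S,4R)-2-(3,4,5-trimethoxyphenyl)-4-[(3,4,5-trimethoxyphenyl)methyl]oxolane-3-carboxylate | COc1cc(C[C@H]2CO[C@H](c3cc(OC)c(OC)c(OC)c3)[C@H]2C(=O)OC)cc(OC)c1OC
F10 | step 2 | methyl 2-[hydroxy(3,4,5-trimethoxyphenyl)methyl]prop-2-enoate (racemic) | COC(=O)C(=C)C(O)c1cc(OC)c(OC)c(OC)c1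
F11 | step 2 | methyl (2Z)-2-(bromomethyl)-3-(3,4,5-trimethoxyphenyl)prop-2-enoate | COC(=O)/C(CBr)=C/c1cc(OC)c(OC)c(OC)c1
A1 | alternative 1 | tert-butyl{[(2S,3R)-2-(3,4,5-trimethoxyphenyl)-4-[(3,4,5-trimethoxyphenyl)methyl]-2,3-dihydrofuran-3-yl]methoxy}dimethylsilane | COc1cc(CC2=CO[C@H](c3cc(OC)c(OC)c(OC)c3)[C@H]2CO[Si](C)(C)C(C)(C)C)cc(OC)c1OC
A2 | alternative 1 | 3-{[tert-butyl(dimethyl)silyl]oxymethyl}-2-(3,4,5-trimethoxyphenyl)-1-[(3,4,5-trimethoxyphenyl)methyl]cyclopropane-1-carbaldehyde (configuration defined at the silyloxymethyl carbon only; the other two ring carbons lose theirs in the key step) | O=CC1(Cc2cc(OC)c(OC)c(OC)c2)C(c2cc(OC)c(OC)c(OC)c2)[C@H]1CO[Si](C)(C)C(C)(C)C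
A3 | alternative 2 | cis-fused 4,6-bis(3,4,5-trimethoxyphenyl)-3,7-dioxabicyclo[3.3.0]octan-2-one (oxolane aryl trans to the lactone carbonyl carbon, lactone aryl anti to the oxolane) | COc1cc([C@@H]3[C@H]2CO[C@H](c4cc(OC)c(OC)c(OC)c4)[C@H]2C(=O)O3)cc(OC)c1OC
A4 | alternative 2 | (5S)-5-(3,4,5-trimethoxyphenyl)furan-2(5H)-one | COc1cc([C@@H]2C=CC(=O)O2)cc(OC)c1OC
A5 | alternative 2 | 5-{chloro[(trimethylsilyl)methoxy]methyl}-1,2,3-trimethoxybenzene (racemic) | COc1cc(C(Cl)OC[Si](C)(C)C)cc(OC)c1OC
A6 | alternative 3 | diethyl (4Z)-2-(3,4,5-trimethoxyphenyl)-4-[(3,4,5-trimethoxyphenyl)methylidene]oxolane-3,3-dicarboxylate (formed racemic at C2; the antipode that maps onto 15 is drawn) | COc1cc(/C=C2\CO[C@H](c3cc(OC)c(OC)c(OC)c3)C2(C(=O)OCC)C(=O)OCC)cc(OC)c1OC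
A7 | alternative 3 | diethyl 2-[(3,4,5-trimethoxyphenyl)methylidene]propanedioate | CCOC(=O)C(=Cc1cc(OC)c(OC)c(OC)c1)C(=O)OCC
A8 | alternative 3 | 5-iodo-1,2,3-trimethoxybenzene | COc1cc(I)cc(OC)c1OC
A9 | alternative 3 | prop-2-yn-1-ol | C#CCO
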